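**Plan**

- Tetrahydroquinoline numbering is used for all compounds; in the azaindanols the carbinol carbon is C5, the inner vinyl carbon C6 and the adjoining ring CH2 C7. The cuts are C5H2 back to C5=O, then Cα–Cβ of the side chain and C6–C7 of the ring in one operation, and finally C5–C6.
- Enabling feature: the quaternary C6 of the saturated ring carries three things. One is a veratryl ring that can stabilise a positive charge at C6. The second is a CH2CH2N chain whose Cα–Cβ bond is the sum of an alkene terminus and an N-acyliminium carbon. The third is ring carbon C7, which can have arrived by a 1,2-shift from an oxygenated C5 beside pyridine carbon C4a.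
- Precursors: an enantiopure 5-(1-veratrylvinyl)azaindan-5-ol silyl ether (from the azaindanone and an α-veratrylvinyl metal made from acetoveratrone) and N-(methoxymethyl)-N-methylacetamide (from N,N-dimethylacetamide).
- Forward: the pyridine, arene and cyclopentane rings are bought and C5–C6 is joined first. The key step then attaches the complete amide chain and enlarges the five-membered ring to the cyclohexanone. Radical deoxygenation at C5 ends the route.
- Stereochemistry: C5 of the tertiary alcohol is secured by salt resolution and is handed over to C6 during the 1,2-shift. C6 is the only stereocentre of the target and is quaternary, so it cannot epimerise afterwards.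

Key step: step 6

Assumption: the 1,2-shift is taken to follow the rotamer model of step 6. Which enantiomer of di-p-toluoyltartaric acid (DTTA) gives the less soluble salt with the (S)-alcohol is to be established by X-ray analysis of the salt; both antipodes of the acid are commercial, so the mirror-image alcohol is equally accessible should the sense of the shift prove reversed.

**Step 1**
Reactants: 1 3',4'-dimethoxyacetophenone
Product: 2 (E)-N'-[1-(3,4-dimethoxyphenyl)ethylidene]-2,4,6-triisopropylbenzenesulfonohydrazide
Conditions: TrisNHNH2 (1.05 equiv), conc. HCl (cat.), MeCN, rt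
Reagents that add atoms: 2,4,6-triisopropylbenzenesulfonyl hydrazide, CC(C)c1cc(C(C)C)c(S(=O)(=O)NN)c(C(C)C)c1
Why: Acid-catalysed hydrazone formation from a methyl ketone, driven by crystallisation of the product; the isopropyl groups block the ortho-lithiation of the sulfonyl arene that would waste base in the next step.

**Step 2**
Reactants: 2 trisylhydrazone; 3 6,7-dihydro-5H-cyclopenta[b]pyridin-5-one
Product: 6 (±)-5-[1-(3,4-dimethoxyphenyl)vinyl]-6,7-dihydro-5H-cyclopenta[b]pyridin-5-ol, via arylvinyllithium 4 (not isolated), via arylvinylcerium dichloride 5 (not isolated)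
Conditions: 2 (1.3 equiv), n-BuLi (2.6 equiv), THF, −78 → 0 °C; anhydrous CeCl3 (1.4 equiv), −78 °C; 3, −78 → −30 °C; aq. NH4Cl
Reagents that add atoms: none
Why: The Shapiro reaction (double deprotonation, loss of sulfinate and N2) delivers the α-arylvinyllithium regiospecifically, and Imamoto transmetalation to cerium makes it nucleophilic but barely basic, so that 1,2-addition should outrun enolisation of the azaindanone and attack on the pyridine ring; C5 is formed as a racemate.

**Step 3**
Reactants: 6 racemic tertiary alcohol
Product: 8 (S)-5-[1-(3,4-dimethoxyphenyl)vinyl]-6,7-dihydro-5H-cyclopenta[b]pyridin-5-ol, via DTTA salt 7 (not isolated)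
Conditions: O,O'-di-p-toluoyltartaric acid (1.0 equiv, enantiomer giving the less soluble salt with the (S)-alcohol), EtOH/EtOAc, 60 °C → rt, recrystallise to constant rotation; filter cake partitioned directly, aq. Na2CO3/CH2Cl2
Reagents that add atoms: none
Why: Classical resolution through diastereomeric salts: the ring nitrogen is basic enough to be protonated by a diacyltartaric acid while this weak acid leaves the tertiary allylic alcohol intact, and fractional crystallisation fixes the C5 configuration, the sole source of chirality of the route.

**Step 4**
Reactants: 8 (S)-alcohol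
Product: 9 (S)-5-[1-(3,4-dimethoxyphenyl)vinyl]-5-(trimethylsilyloxy)-6,7-dihydro-5H-cyclopenta[b]pyridine
Conditions: N-(trimethylsilyl)imidazole (1.5 equiv), CH2Cl2, rt
Reagents that add atoms: N-(trimethylsilyl)imidazole, C[Si](C)(C)n1ccnc1
Why: Silylation of a hindered tertiary alcohol with a neutral, powerful silyl donor leaves C5 untouched, and the silyl ether is chosen because it blocks O-amidomethylation and ionisation of the carbinol and lets the coming 1,2-shift end by loss of a silyl group instead of a proton.

**Step 5**
Reactants: 10 N,N-dimethylacetamide
Product: 11 N-(methoxymethyl)-N-methylacetamide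
Conditions: MeOH, Et4NOTs (0.05 M), graphite anode, steel cathode, undivided cell, constant current, 2.2 F/mol, 10–20 °C; distillation
Reagents that add atoms: methanol, CO
Why: Shono oxidation: anodic two-electron oxidation of the tertiary amide at an N-methyl group and capture by methanol gives the N,O-acetal, and over-oxidation is held back by limiting the charge because the product is harder to oxidise than the starting amide.

**Step 6**
Reactants: 9 (S)-silyl ether; 11 N-(methoxymethyl)-N-methylacetamide
Product: 15 (R)-N-{2-[6-(3,4-dimethoxyphenyl)-5-oxo-5,6,7,8-tetrahydroquinolin-6-yl]ethyl}-N-methylacetamide, via N-silylpyridinium triflate 12 (not isolated), via N-acyliminium triflate 13 (not isolated), via N-silylated ketone triflate 14 (not isolated)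
Conditions: 9, TMSOTf (1.1 equiv), 2,6-di-tert-butyl-4-methylpyridine (0.3 equiv), CH2Cl2, −78 °C; then 11 (1.5 equiv), TMSOTf (1.6 equiv), −78 → 0 °C; aq. NaHCO3
Reagents that add atoms: none
Why: Proposed new method: TMSOTf first silylates the ring nitrogen (12) and ionises 11 to the N-acyliminium triflate 13, whose CH2 carbon is attacked by the unsubstituted alkene terminus of 12 (Cα–Cβ bond) to leave a tertiary C6 cation stabilised by the coplanar veratryl ring, after which the C5–C7 σ bond aligned with the empty orbital shifts to C6 while the C5–O–Si unit collapses to the ketone and returns its silyl group to triflate, so that no proton is set free at any stage. The closest known reaction types are Prins–pinacol cascades, halonium-induced semipinacol ring expansions of 1-(1-arylvinyl)cycloalkanols and the amidoalkylation of styrenes by N-acyliminium ions, and the new element is an N-acyliminium ion as the trigger of the shift. The six-membered carbocycle arises by one-carbon enlargement of the cyclopentane (1,2-alkyl shift, C6–C7 made as C5–C7 breaks) and not by an endo or exo cyclisation. The C6 stereocentre is set by transfer from C5: of the two rotamers about C5–C6 that align the migrating bond, the one holding the flat veratryl ring beside the silyloxy oxygen (whose silyl group can turn away) rather than against the rigid peri C4–H of the pyridinium ring should be lower in energy, and it maps (S)-9 onto (R)-15. Three selectivities are needed: alkene rather than arene or nitrogen as the nucleophile (the styrene terminus is unhindered and much more nucleophilic than the veratryl C–H positions, the most activated of which sits next to the bulky substituent, and the nitrogen is blocked), C7 rather than C4a as the migrating group (a cationic pyridinium carbon migrates poorly and its ring tether hinders bridging), and shift rather than trapping (closure of the amide oxygen onto C6 to a 1,3-oxazinium ion is congested and reversible, ketone formation is not).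

**Step 7**
Reactants: 15 (R)-ketone
Product: 16 (6R)-N-{2-[6-(3,4-dimethoxyphenyl)-5-hydroxy-5,6,7,8-tetrahydroquinolin-6-yl]ethyl}-N-methylacetamide (C5 epimers, carried on together)
Conditions: NaBH4 (2 equiv), MeOH, 0 °C → rt
Reagents that add atoms: none
Why: Borohydride reduction of an electron-poor aryl ketone that spares amide, pyridine and arene; hydride should enter mainly from the less hindered face, but the new C5 carbinol centre is irrelevant because it is erased in step 9.

**Step 8**
Reactants: 16 alcohol
Product: 18 O-{(6R)-6-(3,4-dimethoxyphenyl)-6-[2-(N-methylacetamido)ethyl]-5,6,7,8-tetrahydroquinolin-5-yl} S-methyl dithiocarbonate, via sodium xanthate 17 (not isolated)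
Conditions: NaH (1.2 equiv), CS2 (5 equiv), THF, 0 °C → rt; MeI (1.2 equiv), 0 °C
Reagents that add atoms: carbon disulfide, S=C=S; iodomethane, CI
Why: Xanthate formation, the first half of the Barton–McCombie sequence: the small linear CS2 is the electrophile best suited to an oxygen flanked by a quaternary carbon, the soft xanthate sulfur consumes the MeI far faster than the pyridine nitrogen does in cold THF, and Chugaev elimination is impossible since neither C4a nor C6 bears hydrogen.

**Step 9**
Reactants: 18 xanthate
Product: 19 (R)-N-{2-[6-(3,4-dimethoxyphenyl)-5,6,7,8-tetrahydroquinolin-6-yl]ethyl}-N-methylacetamide (target)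
Conditions: Bu3SnH (2 equiv), AIBN (0.2 equiv), toluene, 100 °C
Reagents that add atoms: none
Why: Barton–McCombie deoxygenation: stannyl radical addition to C=S and fragmentation give the pyridyl-stabilised C5 radical, which takes hydrogen from the stannane; unlike a C5 cation it has no incentive for a 1,2-veratryl shift, since that would trade a benzylic-type radical for an unstabilised tertiary one, so C6 keeps its configuration.

**Compound list**

1 | 3',4'-dimethoxyacetophenone | CC(=O)c1ccc(OC)c(OC)c1 | starting material
2 | (E)-N'-[1-(3,4-dimethoxyphenyl)ethylidene]-2,4,6-triisopropylbenzenesulfonohydrazide | C/C(=N\NS(=O)(=O)c1c(C(C)C)cc(C(C)C)cc1C(C)C)c1ccc(OC)c(OC)c1 | intermediate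
3 | 6,7-dihydro-5H-cyclopenta[b]pyridin-5-one | O=C1CCc2ncccc21 | starting material
4 | [1-(3,4-dimethoxyphenyl)vinyl]lithium | [Li]C(=C)c1ccc(OC)c(OC)c1 | intermediate
5 | dichloro[1-(3,4-dimethoxyphenyl)vinyl]cerium(III) | Cl[Ce](Cl)C(=C)c1ccc(OC)c(OC)c1 | intermediate
6 | (±)-5-[1-(3,4-dimethoxyphenyl)vinyl]-6,7-dihydro-5H-cyclopenta[b]pyridin-5-ol | C=C(c1ccc(OC)c(OC)c1)C1(O)CCc2ncccc21 | intermediate
7 | 1:1 salt of the (S)-alcohol with O,O'-di-p-toluoyltartaric acid (one enantiomer, tartrate stereochemistry not shown) | C=C(c1ccc(OC)c(OC)c1)[C@@]1(O)CCc2[nH+]cccc21.O=C([O-])C(OC(=O)c1ccc(C)cc1)C(OC(=O)c1ccc(C)cc1)C(=O)O | intermediate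
8 | (S)-5-[1-(3,4-dimethoxyphenyl)vinyl]-6,7-dihydro-5H-cyclopenta[b]pyridin-5-ol | C=C(c1ccc(OC)c(OC)c1)[C@@]1(O)CCc2ncccc21 | intermediate
9 | (S)-5-[1-(3,4-dimethoxyphenyl)vinyl]-5-(trimethylsilyloxy)-6,7-dihydro-5H-cyclopenta[b]pyridine | C=C(c1ccc(OC)c(OC)c1)[C@@]1(O[Si](C)(C)C)CCc2ncccc21 | intermediate
10 | N,N-dimethylacetamide | CN(C)C(C)=O | starting material
11 | N-(methoxymethyl)-N-methylacetamide | COCN(C)C(C)=O | intermediate
12 | N-trimethylsilylpyridinium triflate of 9 | C=C(c1ccc(OC)c(OC)c1)[C@@]1(O[Si](C)(C)C)CCc2[n+]([Si](C)(C)C)cccc21.[O-]S(=O)(=O)C(F)(F)F | intermediate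
13 | N-acetyl-N-methylmethaniminium triflate | C=[N+](C)C(C)=O.[O-]S(=O)(=O)C(F)(F)F | intermediate
14 | N-trimethylsilylpyridinium triflate of 15 | COc1ccc([C@]2(CCN(C)C(C)=O)CCc3[n+]([Si](C)(C)C)cccc3C2=O)cc1OC.[O-]S(=O)(=O)C(F)(F)F | intermediate
15 | (R)-N-{2-[6-(3,4-dimethoxyphenyl)-5-oxo-5,6,7,8-tetrahydroquinolin-6-yl]ethyl}-N-methylacetamide | COc1ccc([C@]2(CCN(C)C(C)=O)CCc3ncccc3C2=O)cc1OC | intermediate
16 | (6R)-N-{2-[6-(3,4-dimethoxyphenyl)-5-hydroxy-5,6,7,8-tetrahydroquinolin-6-yl]ethyl}-N-methylacetamide, C5 epimers | COc1ccc([C@]2(CCN(C)C(C)=O)CCc3ncccc3C2O)cc1OC | intermediate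
17 | sodium O-{(6R)-6-(3,4-dimethoxyphenyl)-6-[2-(N-methylacetamido)ethyl]-5,6,7,8-tetrahydroquinolin-5-yl} dithiocarbonate | COc1ccc([C@]2(CCN(C)C(C)=O)CCc3ncccc3C2OC(=S)[S-])cc1OC.[Na+] | intermediate
18 | O-{(6R)-6-(3,4-dimethoxyphenyl)-6-[2-(N-methylacetamido)ethyl]-5,6,7,8-tetrahydroquinolin-5-yl} S-methyl dithiocarbonate | COc1ccc([C@]2(CCN(C)C(C)=O)CCc3ncccc3C2OC(=S)SC)cc1OC | intermediate
19 | (R)-N-{2-[6-(3,4-dimethoxyphenyl)-5,6,7,8-tetrahydroquinolin-6-yl]ethyl}-N-methylacetamide | COc1ccc([C@]2(CCN(C)C(C)=O)CCc3ncccc3C2)cc1OC | target

**Total step count:** 9.
**Longest linear sequence:** 8 (steps 1, 2, 3, 4, 6, 7, 8, 9); step 5 is a one-step side branch.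

**Steps most likely to fail**

1. **Step 6 (proposed new method).**
   - What may go wrong:
     - The iminium ion may be diverted by Friedel–Crafts attack of the veratryl ring or by attachment to the ring nitrogen.
     - The cascade may stop at the oxazinium stage or lose a proton from Cα.
     - The pyridyl carbon may shift in place of C7.
     - The second reactive rotamer may leak through and erode the enantiomeric purity.
   - The fallback uses known chemistry, namely the photoredox radical addition, oxidation and 1,2-alkyl shift of 1-(1-arylvinyl)cycloalkanols, with an N-hydroxyphthalimide ester as the α-amidoalkyl radical source. It sets out from alcohol 8 and comes back at ketone 15.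
   - Commercial N-acetylsarcosine is esterified with N-hydroxyphthalimide (DIC, cat. DMAP, CH2Cl2) to the redox-active ester 1,3-dioxoisoindolin-2-yl N-acetyl-N-methylglycinate F1.
   - Blue-light irradiation of 8 and F1 with fac-Ir(ppy)3 in MeCN at rt should release the radical •CH2N(Me)Ac, which adds to the alkene terminus. The veratryl-stabilised C6 radical is then oxidised by Ir(IV) to the same cation, which expands the ring under neutral conditions.
   - No acid is added, so that Minisci attack on the pyridine stays slow.

2. **Step 3.**
   - What may go wrong: the diastereomeric salts may oil out or co-crystallise, so that no useful enrichment is reached.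
   - The fallback sets out from racemate 6 and comes back at 8. Crystallisation is abandoned and the enantiomers are separated directly by preparative supercritical-fluid chromatography on an immobilised polysaccharide chiral phase (CO2/MeOH with a trace of Et2NH).
   - The absolute configuration is then assigned by anomalous-dispersion X-ray analysis of a hydrobromide salt.
   - This fallback makes no new compound (F0).

3. **Step 8.**
   - What may go wrong: the oxygen flanked by the quaternary carbon may capture CS2 sluggishly, MeI may quaternise the pyridine nitrogen, or the benzylic xanthate may undergo O-to-S rearrangement on handling.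
   - The fallback sets out from ketone 15, bypasses steps 7–9 and comes back at target 19.
   - Ethane-1,2-dithiol and excess BF3·OEt2 (one equivalent is bound by the pyridine) in CH2Cl2 convert the ketone into the dithioketal (R)-N-{2-[6'-(3,4-dimethoxyphenyl)-7',8'-dihydro-6'H-spiro[1,3-dithiolane-2,5'-quinolin]-6'-yl]ethyl}-N-methylacetamide F2. The sulfur-stabilised thionium intermediate gives no incentive for a veratryl shift.
   - Raney nickel in refluxing EtOH (Mozingo reduction) then removes the sulfur.

**Further compounds**

F1 | step 6 | 1,3-dioxoisoindolin-2-yl N-acetyl-N-methylglycinate | CC(=O)N(C)CC(=O)ON1C(=O)c2ccccc2C1=O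
F0 | step 3 | none | none
F2 | step 8 | (R)-N-{2-[6'-(3,4-dimethoxyphenyl)-7',8'-dihydro-6'H-spiro[1,3-dithiolane-2,5'-quinolin]-6'-yl]ethyl}-N-methylacetamide | COc1ccc([C@]2(CCN(C)C(C)=O)CCc3ncccc3C24SCCS4)cc1OC
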